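**Retrosynthetic overview**
- The target is traced back to a 5-hydroxychroman: the prenyl group reaches C6 by aromatic Claisen rearrangement of the 5-O-(1,1-dimethylallyl) ether (C6 is the only free ortho position of O5), followed by O-methylation and MOM removal.
- The chroman is traced back to an achiral (E)-stilbene: the O1–CH2 carbon (C2) is joined to C3 by a CuH-catalysed enantioselective intramolecular hydroalkylation of the C3=C4 double bond. This closes ring C, the only ring made in the route (rings A and B are bought), and sets C3.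
- Enabling feature: C3 is benzylic to ring B, so copper is placed there, and O1 and O5 both flank C4a, so ring A of the precursor can carry two identical O–CH2–OPiv arms. Either arm closes the pyran ring; the spare one is unmasked to the 5-OH that later steers the prenyl group to C6.
- The stilbene comes from a Heck coupling of a ring-A styrene (from 2,4,6-trihydroxybenzaldehyde) with the MOM ether of 4-bromo-3-methoxyphenol.

Key step: step 6

Assumption: (R)-DTBM-SEGPHOS is taken as the ligand antipode that leads to the (3R) series; if a first run shows the opposite sense, the (S)-ligand is used and nothing else changes.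

Step 1
Reactants: 1 2,4,6-trihydroxybenzaldehyde; 2 chloromethyl methyl ether
Product: 3 2,6-dihydroxy-4-(methoxymethoxy)benzaldehyde
Conditions: MOMCl (1.0 equiv), iPr2NEt (1.1 equiv), THF, 0 °C
Reagents that add atoms: chloromethyl methyl ether (2), COCCl
Why: Williamson-type O-alkylation; the para hydroxyl is the most acidic and the only one not hydrogen-bonded to the formyl group, so one equivalent of the chloride should react there first.

Step 2
Reactants: 3 2,6-dihydroxy-4-(methoxymethoxy)benzaldehyde; 4 chloromethyl pivalate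
Product: 5 2,6-bis(pivaloyloxymethoxy)-4-(methoxymethoxy)benzaldehyde
Conditions: chloromethyl pivalate (2.5 equiv), Cs2CO3 (2.5 equiv), NaI (cat.), DMF, rt
Reagents that add atoms: chloromethyl pivalate (4), CC(C)(C)C(=O)OCCl
Why: Williamson O-alkylation through the iodide formed in situ (Finkelstein exchange); Cs2CO3 in DMF should break the chelate of the ortho hydroxyls, and the hindered pivalate carbonyl should resist acyl transfer.

Step 3
Reactants: 5 2,6-bis(pivaloyloxymethoxy)-4-(methoxymethoxy)benzaldehyde; 6 methyltriphenylphosphonium bromide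
Product: 7 2,6-bis(pivaloyloxymethoxy)-4-(methoxymethoxy)styrene
Conditions: Ph3PCH3Br (1.3 equiv), KOtBu (1.2 equiv), THF, 0 °C; then 5, −40 °C to 0 °C
Reagents that add atoms: methyltriphenylphosphonium bromide (6), C[P+](c1ccccc1)(c1ccccc1)c1ccccc1.[Br-]
Why: Wittig methylenation; the non-stabilised ylide, made with a slight deficit of base, should react with the aldehyde far faster than with the hindered pivalate esters.

Step 4
Reactants: 8 4-bromo-3-methoxyphenol; 2 chloromethyl methyl ether
Product: 9 1-bromo-2-methoxy-4-(methoxymethoxy)benzene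
Conditions: MOMCl, iPr2NEt, CH2Cl2, 0 °C to rt
Reagents that add atoms: chloromethyl methyl ether (2), COCCl
Why: Williamson-type protection of the only hydroxyl as its MOM ether.

Step 5
Reactants: 7 2,6-bis(pivaloyloxymethoxy)-4-(methoxymethoxy)styrene; 9 1-bromo-2-methoxy-4-(methoxymethoxy)benzene
Product: 10 (E)-1-[2,6-bis(pivaloyloxymethoxy)-4-(methoxymethoxy)phenyl]-2-[2-methoxy-4-(methoxymethoxy)phenyl]ethene
Conditions: Pd[P(t-Bu)3]2 (3 mol %), Cy2NMe (1.2 equiv), dioxane, 80 °C
Reagents that add atoms: 1-bromo-2-methoxy-4-(methoxymethoxy)benzene (9), COCOc1ccc(Br)c(OC)c1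
Why: Mizoroki–Heck reaction; the aryl group should add to the unsubstituted alkene terminus, and syn β-hydride elimination then gives the E-stilbene under conditions that leave the ester arms untouched.

Step 6
Reactants: 10 (E)-1-[2,6-bis(pivaloyloxymethoxy)-4-(methoxymethoxy)phenyl]-2-[2-methoxy-4-(methoxymethoxy)phenyl]ethene
Product: 12 (3R)-3-[2-methoxy-4-(methoxymethoxy)phenyl]-7-(methoxymethoxy)-5-(pivaloyloxymethoxy)chroman, via benzylic alkylcopper 11 (not isolated)
Conditions: Cu(OAc)2 (6 mol %), (R)-DTBM-SEGPHOS (6.6 mol %), (MeO)2MeSiH (3 equiv), THF, 40 °C; aqueous NH4F work-up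
Reagents that add atoms: none
Why: Proposed new method: the ligated CuH (monovalent copper) made from Cu(OAc)2, the bisphosphine and the silane should add syn across C3=C4, with copper on C3 and hydride on C4, and the benzylic alkylcopper 11 should then displace pivalate from the methylene of one of the two equivalent O–CH2–OPiv arms with retention at the copper-bearing carbon, the copper pivalate being returned to CuH by the silane. The closest known reaction types are the CuH-catalysed enantioselective intramolecular hydroalkylation of halide-tethered styrenes and the CuH-catalysed hydroacetalisation of vinyl arenes with an acetoxy acetal; new here are the acyloxymethyl ether as the electrophile and the 1,2-diaryl alkene. Ring C is closed in the 6-exo-tet mode. The C3 stereocentre is set in the irreversible hydrocupration by the chiral bisphosphine alone (catalyst control, no other stereocentre present). The step needs copper to go to C3 and not to C4 (which would close a five-membered ring): ring A, with two ortho arms and three oxygens, is twisted out of conjugation and electron-rich, so the C–Cu bond should be stabilised only next to the planar ring B. It also needs attack at the arm methylene and not at the ester carbonyl, which the tert-butyl group and a six- rather than eight-membered closure should secure, and the substrate carries no second alkene because the prenyl group is added later.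

Step 7
Reactants: 12 (3R)-3-[2-methoxy-4-(methoxymethoxy)phenyl]-7-(methoxymethoxy)-5-(pivaloyloxymethoxy)chroman
Product: 14 (3R)-3-[2-methoxy-4-(methoxymethoxy)phenyl]-7-(methoxymethoxy)chroman-5-ol, via aryloxymethanol 13 (not isolated)
Conditions: NH3 (7 M in MeOH), rt
Reagents that add atoms: none
Why: Ammonolysis of the pivalate ester frees hemiacetal 13, which collapses to the phenol and formaldehyde; excess ammonia should also bind the formaldehyde and keep it from hydroxymethylating the electron-rich ring, and the MOM ethers are inert to base.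

Step 8
Reactants: 14 (3R)-3-[2-methoxy-4-(methoxymethoxy)phenyl]-7-(methoxymethoxy)chroman-5-ol; 15 tert-butyl 2-methylbut-3-en-2-yl carbonate
Product: 16 (3R)-3-[2-methoxy-4-(methoxymethoxy)phenyl]-7-(methoxymethoxy)-5-(2-methylbut-3-en-2-yloxy)chroman
Conditions: Pd(PPh3)4 (5 mol %), carbonate 15 (1.5 equiv), THF, 0 °C, short reaction time
Reagents that add atoms: tert-butyl 2-methylbut-3-en-2-yl carbonate (15), CC(C)(C)OC(=O)OC(C)(C)C=C
Why: Decarboxylative Tsuji–Trost O-allylation; zerovalent palladium ionises the tertiary carbonate and the phenoxide (the only free hydroxyl) should attack the more substituted allyl terminus under kinetic control to give the tertiary ether.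

Step 9
Reactants: 16 (3R)-3-[2-methoxy-4-(methoxymethoxy)phenyl]-7-(methoxymethoxy)-5-(2-methylbut-3-en-2-yloxy)chroman
Product: 18 (3R)-3-[2-methoxy-4-(methoxymethoxy)phenyl]-7-(methoxymethoxy)-6-(3-methylbut-2-enyl)chroman-5-ol, via ortho-dienone 17 (not isolated)
Conditions: PhNEt2, 120 °C
Reagents that add atoms: none
Why: Aromatic Claisen rearrangement ([3,3]) to C6, the only ortho position of O5 that bears hydrogen (the other is C4a), then tautomerisation of dienone 17; allyl inversion turns the 1,1-dimethylallyl ether into the normal prenyl group, and the basic solvent should suppress cyclisation of the product.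

Step 10
Reactants: 18 (3R)-3-[2-methoxy-4-(methoxymethoxy)phenyl]-7-(methoxymethoxy)-6-(3-methylbut-2-enyl)chroman-5-ol; 19 iodomethane
Product: 20 (3R)-5-methoxy-3-[2-methoxy-4-(methoxymethoxy)phenyl]-7-(methoxymethoxy)-6-(3-methylbut-2-enyl)chroman
Conditions: MeI (3 equiv), K2CO3, acetone, reflux
Reagents that add atoms: iodomethane (19), CI
Why: Williamson methylation of the only free phenol, which sits between the prenyl group and C4a.

Step 11
Reactants: 20 (3R)-5-methoxy-3-[2-methoxy-4-(methoxymethoxy)phenyl]-7-(methoxymethoxy)-6-(3-methylbut-2-enyl)chroman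
Product: 21 (3R)-3-(4-hydroxy-2-methoxyphenyl)-5-methoxy-6-(3-methylbut-2-enyl)chroman-7-ol
Conditions: HCl (3 M aq.)/MeOH 1:10, 45 °C, stopped at full conversion
Reagents that add atoms: none
Why: Acid-catalysed acetal exchange with methanol removes both MOM ethers; dilute acid and a short reaction time should keep the prenyl group from cyclising onto the neighbouring 7-hydroxyl, and C3 is not touched.

**Compound list**
1 | 2,4,6-trihydroxybenzaldehyde | O=Cc1c(O)cc(O)cc1O | starting material
2 | chloromethyl methyl ether (MOMCl) | COCCl | starting material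
3 | 2,6-dihydroxy-4-(methoxymethoxy)benzaldehyde | O=Cc1c(O)cc(OCOC)cc1O | intermediate
4 | chloromethyl pivalate | CC(C)(C)C(=O)OCCl | starting material
5 | 2,6-bis(pivaloyloxymethoxy)-4-(methoxymethoxy)benzaldehyde | O=Cc1c(OCOC(=O)C(C)(C)C)cc(OCOC)cc1OCOC(=O)C(C)(C)C | intermediate
6 | methyltriphenylphosphonium bromide | C[P+](c1ccccc1)(c1ccccc1)c1ccccc1.[Br-] | starting material
7 | 2,6-bis(pivaloyloxymethoxy)-4-(methoxymethoxy)styrene | C=Cc1c(OCOC(=O)C(C)(C)C)cc(OCOC)cc1OCOC(=O)C(C)(C)C | intermediate
8 | 4-bromo-3-methoxyphenol | COc1cc(O)ccc1Br | starting material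
9 | 1-bromo-2-methoxy-4-(methoxymethoxy)benzene | COCOc1ccc(Br)c(OC)c1 | intermediate
10 | (E)-1-[2,6-bis(pivaloyloxymethoxy)-4-(methoxymethoxy)phenyl]-2-[2-methoxy-4-(methoxymethoxy)phenyl]ethene | COCOc1ccc(/C=C/c2c(OCOC(=O)C(C)(C)C)cc(OCOC)cc2OCOC(=O)C(C)(C)C)c(OC)c1 | intermediate
11 | (R)-configured benzylic alkylcopper at C3, monovalent copper, bisphosphine ligand not drawn | COc1cc(OCOC)ccc1[C@@H](Cc1c(OCOC(=O)C(C)(C)C)cc(OCOC)cc1OCOC(=O)C(C)(C)C)[Cu] | intermediate (not isolated)
12 | (3R)-3-[2-methoxy-4-(methoxymethoxy)phenyl]-7-(methoxymethoxy)-5-(pivaloyloxymethoxy)chroman | COc1cc(OCOC)ccc1[C@@H]1COc2cc(OCOC)cc(OCOC(=O)C(C)(C)C)c2C1 | intermediate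
13 | (3R)-5-(hydroxymethoxy)-3-[2-methoxy-4-(methoxymethoxy)phenyl]-7-(methoxymethoxy)chroman (hemiacetal) | COc1cc(OCOC)ccc1[C@@H]1COc2cc(OCOC)cc(OCO)c2C1 | intermediate (not isolated)
14 | (3R)-3-[2-methoxy-4-(methoxymethoxy)phenyl]-7-(methoxymethoxy)chroman-5-ol | COc1cc(OCOC)ccc1[C@@H]1COc2cc(OCOC)cc(O)c2C1 | intermediate
15 | tert-butyl 2-methylbut-3-en-2-yl carbonate | CC(C)(C)OC(=O)OC(C)(C)C=C | starting material
16 | (3R)-3-[2-methoxy-4-(methoxymethoxy)phenyl]-7-(methoxymethoxy)-5-(2-methylbut-3-en-2-yloxy)chroman | COc1cc(OCOC)ccc1[C@@H]1COc2cc(OCOC)cc(OC(C)(C)C=C)c2C1 | intermediate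
17 | (3R)-6-(3-methylbut-2-enyl)-2,4-dienone of ring A (C5 ketone, C6 sp3, mixture at C6) | COc1cc(OCOC)ccc1[C@@H]1COC2=C(C1)C(=O)C(CC=C(C)C)C(OCOC)=C2 | intermediate (not isolated)
18 | (3R)-3-[2-methoxy-4-(methoxymethoxy)phenyl]-7-(methoxymethoxy)-6-(3-methylbut-2-enyl)chroman-5-ol | COc1cc(OCOC)ccc1[C@@H]1COc2cc(OCOC)c(CC=C(C)C)c(O)c2C1 | intermediate
19 | iodomethane | CI | starting material
20 | (3R)-5-methoxy-3-[2-methoxy-4-(methoxymethoxy)phenyl]-7-(methoxymethoxy)-6-(3-methylbut-2-enyl)chroman | COc1cc(OCOC)ccc1[C@@H]1COc2cc(OCOC)c(CC=C(C)C)c(OC)c2C1 | intermediate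
21 | (3R)-3-(4-hydroxy-2-methoxyphenyl)-5-methoxy-6-(3-methylbut-2-enyl)chroman-7-ol | COc1cc(O)ccc1[C@@H]1COc2cc(O)c(CC=C(C)C)c(OC)c2C1 | target

**Step count**
Total steps: 11. Longest linear sequence: 10 (steps 1, 2, 3, 5, 6, 7, 8, 9, 10, 11).

**Steps most likely to fail**

1. Step 6 (proposed new method). Hydrocupration may place copper on C4 and lead to five-membered closure; the alkylcopper may fail to displace pivalate and simply be protonated; CuH may reduce the arms by hydride displacement; or facial selectivity may be poor. Fallback, from 10 back to 12: the same bond is closed by a Lewis acid and the stereocentre is set afterwards. BF3·OEt2 (1 equiv) with 2,6-di-tert-butylpyridine in CH2Cl2 at −78 °C should ionise one arm; the electron-rich stilbene attacks the aryloxymethyl cation through C3 (oxocarbenium–alkene cyclisation of an α-acyloxy ether), and loss of the C3 proton from the C4 cation gives the achiral 3-[2-methoxy-4-(methoxymethoxy)phenyl]-7-(methoxymethoxy)-5-(pivaloyloxymethoxy)-2H-chromene F1. Asymmetric hydrogenation of F1 with [Ir(cod)(L)][B(3,5-(CF3)2C6H3)4] (L = a chiral phosphine–oxazoline, antipode chosen for the 3R product), H2 (50 bar), CH2Cl2, rt, should give 12; this works because no prenyl group is present yet.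

2. Step 2. Double alkylation of the two chelated ortho hydroxyls may stall at the mono-ether, or pivaloyl transfer to the phenoxide may compete. Fallback, from 3 back to 5: the arms are built stepwise. NaH, ClCH2SMe, NaI, DMF should give 2,6-bis(methylthiomethoxy)-4-(methoxymethoxy)benzaldehyde F2; SO2Cl2, CH2Cl2, 0 °C should convert it into 2,6-bis(chloromethoxy)-4-(methoxymethoxy)benzaldehyde F3; CsO2CC(CH3)3 (from pivalic acid and Cs2CO3), DMF, rt, should then give 5.

3. Step 8. The phenoxide may attack the unsubstituted allyl terminus, or the tertiary ether may isomerise to the linear O-prenyl ether, which would put a reverse-prenyl group on C6 in step 9. Fallback, from 14 back to 16: alkylation with 3-chloro-3-methylbut-1-yne (DBU, CuCl2 cat., MeCN, 0 °C) can only give the tertiary ether, (3R)-3-[2-methoxy-4-(methoxymethoxy)phenyl]-7-(methoxymethoxy)-5-(2-methylbut-3-yn-2-yloxy)chroman F4. Semi-hydrogenation (H2, Pd/CaCO3 poisoned with Pb(OAc)2, quinoline, EtOAc) should then give 16.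

**Further compounds**
F1 | step 6 | 3-[2-methoxy-4-(methoxymethoxy)phenyl]-7-(methoxymethoxy)-5-(pivaloyloxymethoxy)-2H-chromene | COc1cc(OCOC)ccc1C1=Cc2c(OCOC(=O)C(C)(C)C)cc(OCOC)cc2OC1
F2 | step 2 | 2,6-bis(methylthiomethoxy)-4-(methoxymethoxy)benzaldehyde | O=Cc1c(OCSC)cc(OCOC)cc1OCSC
F3 | step 2 | 2,6-bis(chloromethoxy)-4-(methoxymethoxy)benzaldehyde | O=Cc1c(OCCl)cc(OCOC)cc1OCCl
F4 | step 8 | (3R)-3-[2-methoxy-4-(methoxymethoxy)phenyl]-7-(methoxymethoxy)-5-(2-methylbut-3-yn-2-yloxy)chroman | COc1cc(OCOC)ccc1[C@@H]1COc2cc(OCOC)cc(OC(C)(C)C#C)c2C1
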